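**Retrosynthetic overview**

1. The strategy rests on the cis‑2,5‑tetrahydrofuran that bridges C4 and C7 of the 14‑membered carbocycle, with the C3 carbinol and the C8 tertiary carbinol each anti to the neighbouring ring C–O bond. This is the pattern left when the (3S,4S,7S,8S)‑bis‑epoxide of a (3E,7E)‑diene is opened with inversion at the methyl‑bearing carbons C4 and C8. Cembrane numbering is used: C1 is the ring CH on the lactone α‑carbon C15, C12 the C(Me)–O–acyl carbon, C16 the lactone carbonyl.
2. Disconnections, last bond first: C11 silyl ether; tetrahydrofuran (O–C4 and O–C8, acid/water epoxide relay); exocyclic methylene (Mannich/elimination); seven‑membered lactone (Wolff rearrangement, ketene captured by O12); C13–C14 (ring‑closing metathesis, then hydrogenation); both epoxides (Shi); C1–C2 (Evans alkylation of a but‑3‑enoyl imide); C12–C13 (chelate‑controlled vinyl addition); C9–C10 (enolate alkylation of a geraniol‑derived bromide).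
3. Rings in the forward direction: 14‑membered carbocycle, then seven‑membered lactone, then the tetrahydrofuran last.

Key step: step 21

Remark (assumption on the chemistry): the Shi ketone of the L series (enantiomer of the usual D‑fructose‑derived catalyst, which gives R,R‑epoxides from E‑trisubstituted alkenes) is taken to give the S,S‑epoxide at each of the two trisubstituted alkenes.

**Step 1**
Reactants: 1 geraniol
Product: 3 geranyl 4‑methoxybenzyl ether, via sodium geranoxide 2 (not isolated)
Conditions: NaH, THF/DMF, 0 °C; then 4‑methoxybenzyl chloride, Bu4NI (cat.), 0 °C to rt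
Reagents that add atoms: 4‑methoxybenzyl chloride, COc1ccc(CCl)cc1
Why: Williamson ether synthesis on a primary allylic alkoxide; the PMB ether can later be removed oxidatively without acid.

**Step 2**
Reactants: 3 geranyl 4‑methoxybenzyl ether
Product: 4 (2E,6E)‑8‑(4‑methoxybenzyloxy)‑2,6‑dimethylocta‑2,6‑dien‑1‑ol
Conditions: SeO2 (0.1 equiv), salicylic acid (0.1 equiv), t‑BuOOH (3 equiv), CH2Cl2, rt, stopped at partial conversion (3 recycled)
Reagents that add atoms: tert‑butyl hydroperoxide, CC(C)(C)OO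
Why: SeO2‑catalysed allylic oxidation (ene reaction, then [2,3]‑shift) takes the E‑methyl group of the remote, more electron‑rich alkene, the alkene beside the ether oxygen being deactivated.

**Step 3**
Reactants: 4 (2E,6E)‑8‑(4‑methoxybenzyloxy)‑2,6‑dimethylocta‑2,6‑dien‑1‑ol
Product: 5 (2E,6E)‑1‑bromo‑8‑(4‑methoxybenzyloxy)‑2,6‑dimethylocta‑2,6‑diene
Conditions: CBr4, PPh3, CH2Cl2, 0 °C
Reagents that add atoms: carbon tetrabromide, BrC(Br)(Br)Br
Why: Appel bromination of a primary allylic alcohol under neutral conditions, without allylic transposition.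

**Step 4**
Reactants: 6 3,3‑dimethoxybutan‑2‑one; 5 (2E,6E)‑1‑bromo‑8‑(4‑methoxybenzyloxy)‑2,6‑dimethylocta‑2,6‑diene
Product: 8 (6E,10E)‑2,2‑dimethoxy‑12‑(4‑methoxybenzyloxy)‑6,10‑dimethyldodeca‑6,10‑dien‑3‑one, via lithium enolate 7 (not isolated)
Conditions: LiN(i‑Pr)2, THF, −78 °C; then 5, DMPU, −78 to −20 °C
Reagents that add atoms: none
Why: Kinetic lithium enolate alkylation: the ketone has α‑hydrogens only on its methyl group and the primary allylic bromide is a good SN2 partner, which joins C9 to C10.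

**Step 5**
Reactants: 8 (6E,10E)‑2,2‑dimethoxy‑12‑(4‑methoxybenzyloxy)‑6,10‑dimethyldodeca‑6,10‑dien‑3‑one
Product: 9 (3R,6E,10E)‑2,2‑dimethoxy‑12‑(4‑methoxybenzyloxy)‑6,10‑dimethyldodeca‑6,10‑dien‑3‑ol
Conditions: (S)‑2‑methyl‑CBS‑oxazaborolidine (0.2 equiv), BH3·SMe2, THF, −30 °C; MeOH quench
Reagents that add atoms: none
Why: Corey–Bakshi–Shibata reduction: the quaternary ketal carbon acts as the large and the CH2 chain as the small substituent, so the (S)‑catalyst should give the (R)‑carbinol at C11, and carbonyl reduction outpaces hydroboration of the trisubstituted alkenes at this temperature.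

**Step 6**
Reactants: 9 (3R,6E,10E)‑2,2‑dimethoxy‑12‑(4‑methoxybenzyloxy)‑6,10‑dimethyldodeca‑6,10‑dien‑3‑ol
Product: 10 (3R,6E,10E)‑3‑hydroxy‑12‑(4‑methoxybenzyloxy)‑6,10‑dimethyldodeca‑6,10‑dien‑2‑one
Conditions: Amberlyst‑15 (cat.), acetone/H2O (20:1), rt
Reagents that add atoms: water, O
Why: Acid‑catalysed ketal hydrolysis under conditions mild enough to spare the PMB ether and the configuration of the α‑hydroxy ketone.

**Step 7**
Reactants: 10 (3R,6E,10E)‑3‑hydroxy‑12‑(4‑methoxybenzyloxy)‑6,10‑dimethyldodeca‑6,10‑dien‑2‑one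
Product: 12 (3R,4R,7E,11E)‑13‑(4‑methoxybenzyloxy)‑3,7,11‑trimethyltrideca‑1,7,11‑triene‑3,4‑diol, via magnesium alkoxide chelate 11 (not isolated)
Conditions: CH2=CHMgBr (3.5 equiv), THF, −78 to −40 °C; aq. NH4Cl
Reagents that add atoms: vinylmagnesium bromide, C=C[Mg]Br
Why: Cram‑chelate Grignard addition: the first equivalent forms the magnesium alkoxide, whose five‑membered chelate with the carbonyl exposes the face on the side of the C11 hydrogen, so vinyl should add to give the (11R,12R)‑diol and bring in C13.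

**Step 8**
Reactants: 12 (3R,4R,7E,11E)‑13‑(4‑methoxybenzyloxy)‑3,7,11‑trimethyltrideca‑1,7,11‑triene‑3,4‑diol
Product: 13 (3R,4R,7E,11E)‑4‑(tert‑butyldimethylsilyloxy)‑13‑(4‑methoxybenzyloxy)‑3,7,11‑trimethyltrideca‑1,7,11‑trien‑3‑ol
Conditions: TBSOTf (1.1 equiv), 2,6‑lutidine, CH2Cl2, −78 °C
Reagents that add atoms: tert‑butyldimethylsilyl trifluoromethanesulfonate, CC(C)(C)[Si](C)(C)OS(=O)(=O)C(F)(F)F
Why: Silylation with a silyl triflate at low temperature distinguishes the secondary hydroxyl from the neighbouring tertiary one on steric grounds.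

**Step 9**
Reactants: 13 (3R,4R,7E,11E)‑4‑(tert‑butyldimethylsilyloxy)‑13‑(4‑methoxybenzyloxy)‑3,7,11‑trimethyltrideca‑1,7,11‑trien‑3‑ol
Product: 14 (2E,6E,10R,11R)‑10‑(tert‑butyldimethylsilyloxy)‑3,7,11‑trimethyltrideca‑2,6,12‑triene‑1,11‑diol
Conditions: DDQ (1.2 equiv), CH2Cl2/pH 7 phosphate buffer, 0 °C
Reagents that add atoms: none
Why: Oxidative PMB cleavage (hydride abstraction from the electron‑rich benzylic position, then hydrolysis) leaves the silyl ether, the alkenes and the tertiary alcohol untouched.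

**Step 10**
Reactants: 14 (2E,6E,10R,11R)‑10‑(tert‑butyldimethylsilyloxy)‑3,7,11‑trimethyltrideca‑2,6,12‑triene‑1,11‑diol
Product: 16 (3R,4R,7E,11E)‑13‑bromo‑4‑(tert‑butyldimethylsilyloxy)‑3,7,11‑trimethyltrideca‑1,7,11‑trien‑3‑ol, via allylic mesylate 15 (not isolated)
Conditions: MsCl, Et3N, THF, −40 °C; then LiBr, −40 to 0 °C
Reagents that add atoms: lithium bromide, [Li+].[Br-]
Why: Sulfonylation of the primary allylic alcohol and Finkelstein‑type SN2 displacement by bromide; the hindered tertiary hydroxyl does not react with MsCl at −40 °C.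

**Step 11**
Reactants: 17 but‑3‑enoic acid; 18 (S)‑4‑benzyloxazolidin‑2‑one
Product: 20 (S)‑4‑benzyl‑3‑(but‑3‑enoyl)oxazolidin‑2‑one, via pivalic mixed anhydride 19 (not isolated)
Conditions: t‑BuCOCl, Et3N, THF, −20 °C; then 18, LiCl, −20 °C to rt
Reagents that add atoms: none
Why: N‑acylation of the oxazolidinone through a mixed anhydride under LiCl/Et3N, conditions mild enough to keep the β,γ‑double bond out of conjugation.

**Step 12**
Reactants: 20 (S)‑4‑benzyl‑3‑(but‑3‑enoyl)oxazolidin‑2‑one; 16 (3R,4R,7E,11E)‑13‑bromo‑4‑(tert‑butyldimethylsilyloxy)‑3,7,11‑trimethyltrideca‑1,7,11‑trien‑3‑ol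
Product: 22 alkylated imide with the full acyclic carbon chain (2S in the acyl chain), via sodium dienolate 21 (not isolated)
Conditions: 20 (2 equiv), NaN(SiMe3)2 (1.9 equiv), THF, −78 °C; then 16, −78 to −40 °C
Reagents that add atoms: none
Why: Evans asymmetric alkylation: the chelated sodium (Z)‑dienolate should react at its α‑carbon with the allylic bromide on the face away from the benzyl group, which joins C1 to C2 and sets C1, and the enolate is too weak a base to be quenched by the tertiary hydroxyl.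

**Step 13**
Reactants: 22 alkylated imide
Product: 23 acyclic (3S,4S,7S,8S)‑bis‑epoxide
Conditions: Shi ketone of the L series (0.6 equiv), KHSO5 (as 2KHSO5·KHSO4·K2SO4), K2CO3, Bu4NHSO4 (cat.), MeCN/CH2(OMe)2/aq. Na2B4O7 buffer, 0 °C
Reagents that add atoms: potassium peroxymonosulfate, [K+].[O-]S(=O)(=O)OO
Why: Shi asymmetric epoxidation: the chiral dioxirane should oxidise only the two electron‑rich trisubstituted alkenes (the vinyl groups are inert), each under reagent control through the spiro transition state, and removing these alkenes before metathesis leaves the carbene no six‑membered closure onto C8.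

**Step 14**
Reactants: 23 acyclic (3S,4S,7S,8S)‑bis‑epoxide
Product: 24 14‑membered carbocycle with the C13–C14 alkene
Conditions: second‑generation Grubbs catalyst RuCl2(=CHPh)(PCy3)(H2IMes) (10 mol%), 1,4‑benzoquinone (20 mol%), CH2Cl2 (0.5 mM), 40 °C
Reagents that add atoms: none
Why: Ring‑closing metathesis between the only two alkenes left, helped at the hindered end by the free allylic hydroxyl and by high dilution; the alkene geometry (E expected) does not matter.

**Step 15**
Reactants: 24 14‑membered carbocycle with the C13–C14 alkene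
Product: 25 saturated macrocyclic imide
Conditions: H2 (1 atm), PtO2 (cat.), EtOAc, rt
Reagents that add atoms: none
Why: Heterogeneous hydrogenation of the 1,2‑disubstituted alkene; platinum is chosen to avoid hydrogenolysis of the allylic C–O bond, and trialkyl epoxides are stable to it.

**Step 16**
Reactants: 25 saturated macrocyclic imide
Product: 26 macrocyclic lithium carboxylate
Conditions: LiOH, H2O2, THF/H2O, 0 °C; Na2SO3; auxiliary extracted; acid released at pH 5 (NaH2PO4, 0 °C), extracted and returned at once to the lithium salt with 1.0 equiv LiOH; freeze‑dried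
Reagents that add atoms: hydrogen peroxide, OO; lithium hydroxide, [Li+].[OH-]
Why: Hydroperoxide cleavage of the Evans imide at the exocyclic carbonyl should leave C1 unepimerised, and the acid is held as its salt so that the carboxyl group cannot open the 3,4‑epoxide.

**Step 17**
Reactants: 26 macrocyclic lithium carboxylate
Product: 28 macrocyclic diazoketone, via isobutyl carbonic anhydride 27 (not isolated)
Conditions: i‑BuOCOCl, N‑methylmorpholine (0.1 equiv), THF, −20 °C; then CH2N2, Et2O, −20 to 0 °C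
Reagents that add atoms: diazomethane, C=[N+]=[N-]
Why: First half of the Arndt–Eistert homologation (diazomethane supplies C15); without an acyl‑transfer catalyst and at or below 0 °C the hindered tertiary C12 hydroxyl should not intercept the activated acid before diazomethane does.

**Step 18**
Reactants: 28 macrocyclic diazoketone
Product: 30 bis‑epoxy seven‑membered lactone, via ketene 29 (not isolated)
Conditions: hν (Hg lamp, Pyrex), benzene (1 mM), i‑Pr2NEt (0.2 equiv), rt
Reagents that add atoms: none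
Why: Photochemical Wolff rearrangement, in which C1 migrates with retention, gives a ketene that the tertiary C12 hydroxyl should capture across the ring, closing the seven‑membered lactone on an alcohol that few other acylating agents reach.

**Step 19**
Reactants: 30 bis‑epoxy seven‑membered lactone
Product: 32 α‑(dimethylaminomethyl) lactone, via lithium lactone enolate 31 (not isolated)
Conditions: LiN(i‑Pr)2, THF, −78 °C; then CH2=NMe2+ I−, −78 to 0 °C
Reagents that add atoms: N,N‑dimethylmethyleneiminium iodide (Eschenmoser's salt), C=[N+](C)C.[I-]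
Why: Mannich reaction of the lactone enolate; only C15 carries α‑hydrogens, and the new centre at C15 is removed in the next step.

**Step 20**
Reactants: 32 α‑(dimethylaminomethyl) lactone
Product: 34 α‑methylene lactone bis‑epoxide, via trimethylammonium iodide 33 (not isolated)
Conditions: MeI (excess), CH2Cl2/MeOH, rt; evaporation; then NaHCO3 (aq.)/CH2Cl2, rt
Reagents that add atoms: none
Why: N‑methylation followed by E1cB (Hofmann‑type) loss of trimethylamine should give the exocyclic enoate under conditions the epoxides tolerate.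

**Step 21**
Reactants: 34 α‑methylene lactone bis‑epoxide
Product: 36 C11 silyl ether of querciformolide D, via bicyclic epoxonium ion 35 (not isolated)
Conditions: (1S)‑(+)‑10‑camphorsulfonic acid (0.1 equiv), H2O (3 equiv), CH2Cl2 (5 mM), −20 to 0 °C
Reagents that add atoms: water, O
Why: Reversible protonation of the 3,4‑epoxide lets the oxygen of the 7,8‑epoxide attack C4 from the rear, and the bicyclic epoxonium ion 35 is then opened by water at its tertiary carbon C8; if water opens the 7,8‑epoxide at C8 first, the C7 hydroxyl closes on C4 and the same product results. The closest known reaction type is the Brønsted acid‑triggered, water‑terminated epoxide‑opening cascade (epoxonium relay) of bis‑epoxides from 1,5‑dienes to hydroxylated 2,5‑disubstituted tetrahydrofurans, here applied across a 14‑membered ring. The tetrahydrofuran (O, C4, C5, C6, C7) closes 5‑exo‑tet. C4 and C8 are set by stereospecific inversion of the 4S and 8S epoxide carbons (to 4R and 8R), while C3 and C7 keep their oxygen and configuration, so the outcome is fixed by the epoxides made in step 13. The step needs the ring oxygen and not water to reach C4, the relay to run from the 7,8‑epoxide towards C4 and not the reverse, and water and not an internal oxygen to reach C8: the first two should hold because only this closure is both 5‑exo and at a methyl‑bearing tertiary carbon (the reverse sense would need 5‑exo attack at secondary C7 or 6‑endo attack at C8) and water is kept scarce, the third because O11 is silylated, O12 is acylated in the lactone and the conjugated lactone is indifferent to weak acid.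

**Step 22**
Reactants: 36 C11 silyl ether of querciformolide D
Product: 37 querciformolide D
Conditions: HF·pyridine, pyridine, THF, 0 °C to rt
Reagents that add atoms: none
Why: Fluoride‑mediated desilylation under pyridine buffering, which the methylene lactone, the tetrahydrofuran and the tertiary alcohols should tolerate.

**Compound list**

1 | geraniol, (2E)‑3,7‑dimethylocta‑2,6‑dien‑1‑ol | CC(C)=CCC/C(C)=C/CO | starting material
2 | sodium geranoxide | CC(C)=CCC/C(C)=C/C[O-].[Na+] | intermediate (not isolated)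
3 | geranyl 4‑methoxybenzyl ether | COc1ccc(COC/C=C(\C)CCC=C(C)C)cc1 | intermediate
4 | (2E,6E)‑8‑(4‑methoxybenzyloxy)‑2,6‑dimethylocta‑2,6‑dien‑1‑ol | COc1ccc(COC/C=C(\C)CC/C=C(\C)CO)cc1 | intermediate
5 | (2E,6E)‑1‑bromo‑8‑(4‑methoxybenzyloxy)‑2,6‑dimethylocta‑2,6‑diene (C2–C9) | COc1ccc(COC/C=C(\C)CC/C=C(\C)CBr)cc1 | intermediate
6 | 3,3‑dimethoxybutan‑2‑one | CC(=O)C(C)(OC)OC | starting material
7 | lithium 3,3‑dimethoxybut‑1‑en‑2‑olate | [Li+].[O-]C(=C)C(C)(OC)OC | intermediate (not isolated)
8 | (6E,10E)‑2,2‑dimethoxy‑12‑(4‑methoxybenzyloxy)‑6,10‑dimethyldodeca‑6,10‑dien‑3‑one | COc1ccc(COC/C=C(\C)CC/C=C(\C)CCC(=O)C(C)(OC)OC)cc1 | intermediate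
9 | (3R,6E,10E)‑2,2‑dimethoxy‑12‑(4‑methoxybenzyloxy)‑6,10‑dimethyldodeca‑6,10‑dien‑3‑ol (11R in cembrane numbering) | COc1ccc(COC/C=C(\C)CC/C=C(\C)CC[C@@H](O)C(C)(OC)OC)cc1 | intermediate
10 | (3R,6E,10E)‑3‑hydroxy‑12‑(4‑methoxybenzyloxy)‑6,10‑dimethyldodeca‑6,10‑dien‑2‑one | COc1ccc(COC/C=C(\C)CC/C=C(\C)CC[C@@H](O)C(C)=O)cc1 | intermediate
11 | bromomagnesium alkoxide of 10 (five‑membered chelate with the ketone) | COc1ccc(COC/C=C(\C)CC/C=C(\C)CC[C@@H](O[Mg]Br)C(C)=O)cc1 | intermediate (not isolated)
12 | (3R,4R,7E,11E)‑13‑(4‑methoxybenzyloxy)‑3,7,11‑trimethyltrideca‑1,7,11‑triene‑3,4‑diol (11R,12R in cembrane numbering) | COc1ccc(COC/C=C(\C)CC/C=C(\C)CC[C@@H](O)[C@](C)(O)C=C)cc1 | intermediate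
13 | (3R,4R,7E,11E)‑4‑(tert‑butyldimethylsilyloxy)‑13‑(4‑methoxybenzyloxy)‑3,7,11‑trimethyltrideca‑1,7,11‑trien‑3‑ol | COc1ccc(COC/C=C(\C)CC/C=C(\C)CC[C@@H](O[Si](C)(C)C(C)(C)C)[C@](C)(O)C=C)cc1 | intermediate
14 | (2E,6E,10R,11R)‑10‑(tert‑butyldimethylsilyloxy)‑3,7,11‑trimethyltrideca‑2,6,12‑triene‑1,11‑diol | OC/C=C(\C)CC/C=C(\C)CC[C@@H](O[Si](C)(C)C(C)(C)C)[C@](C)(O)C=C | intermediate
15 | primary methanesulfonate of 14 | CS(=O)(=O)OC/C=C(\C)CC/C=C(\C)CC[C@@H](O[Si](C)(C)C(C)(C)C)[C@](C)(O)C=C | intermediate (not isolated)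
16 | (3R,4R,7E,11E)‑13‑bromo‑4‑(tert‑butyldimethylsilyloxy)‑3,7,11‑trimethyltrideca‑1,7,11‑trien‑3‑ol | BrC/C=C(\C)CC/C=C(\C)CC[C@@H](O[Si](C)(C)C(C)(C)C)[C@](C)(O)C=C | intermediate
17 | but‑3‑enoic acid | C=CCC(=O)O | starting material
18 | (S)‑4‑benzyloxazolidin‑2‑one | O=C1N[C@@H](Cc2ccccc2)CO1 | starting material
19 | but‑3‑enoic pivalic anhydride | C=CCC(=O)OC(=O)C(C)(C)C | intermediate (not isolated)
20 | (S)‑4‑benzyl‑3‑(but‑3‑enoyl)oxazolidin‑2‑one | C=CCC(=O)N1[C@@H](Cc2ccccc2)COC1=O | intermediate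
21 | sodium (Z)‑dienolate of 20 | [Na+].[O-]/C(=C\C=C)N1[C@@H](Cc2ccccc2)COC1=O | intermediate (not isolated)
22 | (S)‑4‑benzyl‑3‑[(2S,4E,8E,12R,13R)‑12‑(tert‑butyldimethylsilyloxy)‑2‑ethenyl‑13‑hydroxy‑5,9,13‑trimethylpentadeca‑4,8,14‑trienoyl]oxazolidin‑2‑one | C=C[C@H](C/C=C(\C)CC/C=C(\C)CC[C@@H](O[Si](C)(C)C(C)(C)C)[C@](C)(O)C=C)C(=O)N1[C@@H](Cc2ccccc2)COC1=O | intermediate
23 | bis‑epoxide of 22 at both trisubstituted alkenes; cembrane numbering 1S,3S,4S,7S,8S,11R,12R | C=C[C@H](C[C@@H]1O[C@@]1(C)CC[C@@H]1O[C@@]1(C)CC[C@@H](O[Si](C)(C)C(C)(C)C)[C@](C)(O)C=C)C(=O)N1[C@@H](Cc2ccccc2)COC1=O | intermediate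
24 | 14‑membered carbocycle: 13E‑alkene, imide on C1, 3,4‑ and 7,8‑epoxides, C11 silyl ether, C12 tertiary alcohol (1S,3S,4S,7S,8S,11R,12R) | C[C@@]1(O)/C=C/[C@@H](C(=O)N2[C@@H](Cc3ccccc3)COC2=O)C[C@@H]2O[C@@]2(C)CC[C@@H]2O[C@@]2(C)CC[C@H]1O[Si](C)(C)C(C)(C)C | intermediate
25 | 13,14‑dihydro derivative of 24 (same centres; C1 is now labelled R only because the priority order changes) | C[C@@]1(O)CC[C@@H](C(=O)N2[C@@H](Cc3ccccc3)COC2=O)C[C@@H]2O[C@@]2(C)CC[C@@H]2O[C@@]2(C)CC[C@H]1O[Si](C)(C)C(C)(C)C | intermediate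
26 | lithium salt of the macrocyclic C1 carboxylic acid (1R,3S,4S,7S,8S,11R,12R) | C[C@@]1(O)CC[C@@H](C(=O)[O-])C[C@@H]2O[C@@]2(C)CC[C@@H]2O[C@@]2(C)CC[C@H]1O[Si](C)(C)C(C)(C)C.[Li+] | intermediate
27 | isobutyl carbonic anhydride of that acid | C[C@@]1(O)CC[C@@H](C(=O)OC(=O)OCC(C)C)C[C@@H]2O[C@@]2(C)CC[C@@H]2O[C@@]2(C)CC[C@H]1O[Si](C)(C)C(C)(C)C | intermediate (not isolated)
28 | macrocyclic diazomethyl ketone on C1 | C[C@@]1(O)CC[C@@H](C(=O)C=[N+]=[N-])C[C@@H]2O[C@@]2(C)CC[C@@H]2O[C@@]2(C)CC[C@H]1O[Si](C)(C)C(C)(C)C | intermediate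
29 | ketene on C1 (C15=C16=O) | C[C@@]1(O)CC[C@@H](C=C=O)C[C@@H]2O[C@@]2(C)CC[C@@H]2O[C@@]2(C)CC[C@H]1O[Si](C)(C)C(C)(C)C | intermediate (not isolated)
30 | macrocyclic bis‑epoxy seven‑membered lactone (C16 to O12), C11 silyl ether (1R,3S,4S,7S,8S,11R,12R) | O=C1O[C@]2(C)CC[C@@H](C1)C[C@@H]1O[C@@]1(C)CC[C@@H]1O[C@@]1(C)CC[C@H]2O[Si](C)(C)C(C)(C)C | intermediate
31 | lithium enolate of lactone 30 | [Li+].[O-]C1O[C@]2(C)CC[C@@H](C=1)C[C@@H]1O[C@@]1(C)CC[C@@H]1O[C@@]1(C)CC[C@H]2O[Si](C)(C)C(C)(C)C | intermediate (not isolated)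
32 | C15‑(dimethylaminomethyl) lactone (C15 epimers, inconsequential) | CN(C)CC1C(=O)O[C@]2(C)CC[C@@H]1C[C@@H]1O[C@@]1(C)CC[C@@H]1O[C@@]1(C)CC[C@H]2O[Si](C)(C)C(C)(C)C | intermediate
33 | C15‑(trimethylammoniomethyl) lactone iodide | C[N+](C)(C)CC1C(=O)O[C@]2(C)CC[C@@H]1C[C@@H]1O[C@@]1(C)CC[C@@H]1O[C@@]1(C)CC[C@H]2O[Si](C)(C)C(C)(C)C.[I-] | intermediate (not isolated)
34 | α‑methylene lactone bis‑epoxide, C11 silyl ether (1R,3S,4S,7S,8S,11R,12R) | C=C1C(=O)O[C@]2(C)CC[C@@H]1C[C@@H]1O[C@@]1(C)CC[C@@H]1O[C@@]1(C)CC[C@H]2O[Si](C)(C)C(C)(C)C | intermediate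
35 | bicyclic epoxonium ion: oxygen bonded to C4, C7 and C8, free C3 hydroxyl | C=C1C(=O)O[C@]2(C)CC[C@@H]1C[C@H](O)[C@@]1(C)CC[C@@H]3[O+]1[C@@]3(C)CC[C@H]2O[Si](C)(C)C(C)(C)C | intermediate (not isolated)
36 | 11‑O‑(tert‑butyldimethylsilyl)querciformolide D (1R,3S,4R,7S,8R,11R,12R) | C=C1C(=O)O[C@]2(C)CC[C@@H]1C[C@H](O)[C@@]1(C)CC[C@H](O1)[C@](C)(O)CC[C@H]2O[Si](C)(C)C(C)(C)C | intermediate
37 | querciformolide D (1R,3S,4R,7S,8R,11R,12R) | C=C1C(=O)O[C@]2(C)CC[C@@H]1C[C@H](O)[C@@]1(C)CC[C@H](O1)[C@](C)(O)CC[C@H]2O | target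

**Totals**

Total step count: 22 steps.
Longest linear sequence: 21 steps (steps 1–10 and 12–22, from geraniol); step 11 is the only step off this line.

**Steps most likely to fail**

Step 21 (epoxide relay). What may go wrong: the relay may be diverted. The possible processes are closure in the reverse sense (the 3,4‑epoxide oxygen attacking the protonated 7,8‑epoxide), hydration of the 3,4‑epoxide before the ring oxygen arrives, attack of the silyl ether oxygen on C8 with loss of silicon, and, once the C3 hydroxyl is free, its conjugate addition to the exocyclic enoate or acid‑induced migration of the exocyclic double bond. Fallback: the relay is moved ahead of the methylenation. This removes the conjugate acceptor from the relay step and tests the relay on a second, differently shaped macrocycle; it does not by itself correct a wrong‑sense relay. The fallback sets out from lactone 30. The same acid and water treatment should give the saturated tetrahydrofuran diol F1. Both new hydroxyls would be capped with N‑(trimethylsilyl)imidazole to give the bis(trimethylsilyl) ether F2. Deprotonation with LiN(i‑Pr)2 and reaction with Eschenmoser's salt would give the Mannich base F3, and quaternisation with MeI followed by NaHCO3 would give the tris‑silylated α‑methylene lactone F4. HF·pyridine would then remove all three silyl groups, and the sequence comes back to the route at 37.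

Step 14 (ring‑closing metathesis). What may go wrong: slow initiation at the vinyl group on the quaternary carbinol carbon may let intermolecular metathesis and ruthenium hydride‑induced migration of the C1 vinyl group into conjugation with the imide outrun the 14‑membered closure. Fallback: the order of the two ring closures is reversed, so that metathesis only has to close a seven‑membered ring. The fallback sets out from bis‑epoxide 23. Cleavage with LiOH/H2O2 as in step 16 would give the acyclic lithium carboxylate F5, in which no hydroxyl lies within reach of the activated acid. Activation with isobutyl chloroformate and diazomethane as in step 17 would give the diazoketone F6. Photolysis at high dilution as in step 18 would let the C12 hydroxyl capture the ketene, now closing the 15‑membered macrolactone F7. Metathesis of the two vinyl groups of F7 with the same ruthenium catalyst would give the cycloheptene lactone F8, and hydrogenation over PtO2 brings the sequence back at 30.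

Step 18 (Wolff rearrangement with transannular capture). What may go wrong: the hindered tertiary hydroxyl may capture the ketene too slowly, so that it is lost to dimerisation or to adventitious water. Fallback: the ketene is captured on purpose with water and the lactone is closed by nucleophile‑catalysed acyl transfer. The fallback sets out from diazoketone 28. Photolysis in THF/H2O containing Et3N would give the homologous acid, kept as its triethylammonium salt F9 so that it cannot open the 3,4‑epoxide. Treatment with 2‑methyl‑6‑nitrobenzoic anhydride, DMAP and Et3N at high dilution (Shiina lactonisation) would then acylate the C12 hydroxyl through the acylpyridinium ion, and the sequence comes back at 30.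

**Further compounds**

F1 | step 21 | saturated seven‑membered lactone with the C4–C7 tetrahydrofuran, free C3 and C8 hydroxyls, C11 silyl ether | O=C1O[C@]2(C)CC[C@@H](C1)C[C@H](O)[C@@]1(C)CC[C@H](O1)[C@](C)(O)CC[C@H]2O[Si](C)(C)C(C)(C)C
F2 | step 21 | 3,8‑bis(trimethylsilyl) ether of F1 | O=C1O[C@]2(C)CC[C@@H](C1)C[C@H](O[Si](C)(C)C)[C@@]1(C)CC[C@H](O1)[C@](C)(O[Si](C)(C)C)CC[C@H]2O[Si](C)(C)C(C)(C)C
F3 | step 21 | C15‑(dimethylaminomethyl) derivative of F2 (C15 epimers) | CN(C)CC1C(=O)O[C@]2(C)CC[C@@H]1C[C@H](O[Si](C)(C)C)[C@@]1(C)CC[C@H](O1)[C@](C)(O[Si](C)(C)C)CC[C@H]2O[Si](C)(C)C(C)(C)C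
F4 | step 21 | 3,8‑bis‑O‑(trimethylsilyl)‑11‑O‑(tert‑butyldimethylsilyl)querciformolide D | C=C1C(=O)O[C@]2(C)CC[C@@H]1C[C@H](O[Si](C)(C)C)[C@@]1(C)CC[C@H](O1)[C@](C)(O[Si](C)(C)C)CC[C@H]2O[Si](C)(C)C(C)(C)C
F5 | step 14 | acyclic bis‑epoxy lithium carboxylate from 23 | C=C[C@H](C[C@@H]1O[C@@]1(C)CC[C@@H]1O[C@@]1(C)CC[C@@H](O[Si](C)(C)C(C)(C)C)[C@](C)(O)C=C)C(=O)[O-].[Li+]
F6 | step 14 | acyclic bis‑epoxy diazoketone | C=C[C@H](C[C@@H]1O[C@@]1(C)CC[C@@H]1O[C@@]1(C)CC[C@@H](O[Si](C)(C)C(C)(C)C)[C@](C)(O)C=C)C(=O)C=[N+]=[N-]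
F7 | step 14 | 15‑membered macrolactone (C16 to O12) carrying vinyl groups on C1 and C12 | C=C[C@@H]1C[C@@H]2O[C@@]2(C)CC[C@@H]2O[C@@]2(C)CC[C@@H](O[Si](C)(C)C(C)(C)C)[C@@](C)(C=C)OC(=O)C1
F8 | step 14 | 13,14‑didehydro derivative of lactone 30 (cycloheptene lactone) | O=C1O[C@]2(C)C=C[C@@H](C1)C[C@@H]1O[C@@]1(C)CC[C@@H]1O[C@@]1(C)CC[C@H]2O[Si](C)(C)C(C)(C)C
F9 | step 18 | triethylammonium salt of the homologous macrocyclic acid (C1–CH2–CO2H) | C[C@@]1(O)CC[C@@H](CC(=O)[O-])C[C@@H]2O[C@@]2(C)CC[C@@H]2O[C@@]2(C)CC[C@H]1O[Si](C)(C)C(C)(C)C.CC[NH+](CC)CC
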